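**Retrosynthetic overview**
- Target 22 ← allylic oxidation at C15 and chelation-controlled reduction at C12 ← keto allylic alcohol 19 ← acid fragmentation / Peterson elimination of photoadduct 17.
- Enabling feature: in the bicyclo[3.2.1]octene of rings C and D, the carbinol carbon C12 is the one-carbon bridge between bridgeheads C11 and C13. Together with C8=C9 and the C14 methylene, atoms C8, C9, C11, C12, C13, C14 are a masked anisole ring, so the two-carbon bridge C15–C16 (with C17) can be added across C11/C13 of a flat arene.
- Key disconnection: arene–alkene meta photocycloaddition, a (3+2) addition of dioxole 16 to arene 11, closes ring D and removes the whole enone bridge in one cut.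
- Arene 11 ← epoxide–arene cyclisation (ring B, quaternary C10) of epoxy alcohol 9 ← (R)-α-cyclocitral 6 + 4-methoxybenzyl Grignard 7; 6 ← CBS reduction and Wittig–Still rearrangement from enone 1.
- Ring order: A (bought), C (bought as arene), B (step 7), D (step 11).

Key step: step 11

Remark: atoms carry the diterpenoid numbers C1–C20 (C15 = ketone carbon, C16/C17 = methylene unit), and faces are named relative to the C10 methyl C20.

**Route**

Step 1
Reactants: 1 2,4,4-trimethylcyclohex-2-en-1-one
Product: 2 (S)-2,4,4-trimethylcyclohex-2-en-1-ol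
Conditions: (R)-2-methyl-CBS-oxazaborolidine (10 mol%), BH3·SMe2, THF, −20 °C
Reagents that add atoms: none
Why: Corey–Bakshi–Shibata reduction, in which the methyl-bearing alkenyl arm acts as the large group so that hydride should reach one carbonyl face and give the (S)-carbinol at C1.

Step 2
Reactants: 2 (S)-2,4,4-trimethylcyclohex-2-en-1-ol
Product: 3 tributyl({[(1S)-2,4,4-trimethylcyclohex-2-en-1-yl]oxy}methyl)stannane
Conditions: KH, THF, 0 °C; then ICH2SnBu3, rt
Reagents that add atoms: (iodomethyl)tributylstannane, CCCC[Sn](CCCC)(CCCC)CI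
Why: Williamson etherification of the potassium alkoxide with a primary iodide, which leaves the C1 stereocentre untouched.

Step 3
Reactants: 3 tributyl({[(1S)-2,4,4-trimethylcyclohex-2-en-1-yl]oxy}methyl)stannane
Product: 5 [(1R)-2,6,6-trimethylcyclohex-2-en-1-yl]methanol ((R)-α-cyclogeraniol), via lithiomethyl ether 4 (not isolated)
Conditions: n-BuLi, THF, −78 → −40 °C; then H2O
Reagents that add atoms: none
Why: Tin–lithium exchange followed by Wittig–Still (2,3)-sigmatropic rearrangement, whose suprafacial course should transfer the C1–O chirality to the new C5–C6 bond and move the olefin to C1=C10.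

Step 4
Reactants: 5 (R)-α-cyclogeraniol
Product: 6 (1R)-2,6,6-trimethylcyclohex-2-ene-1-carbaldehyde ((R)-α-cyclocitral)
Conditions: Dess–Martin periodinane, NaHCO3, CH2Cl2, 0 °C
Reagents that add atoms: none
Why: Dess–Martin oxidation under buffered, non-enolising conditions, which should keep the β,γ-olefin in place and the C5 stereocentre intact.

Step 5
Reactants: 6 (R)-α-cyclocitral; 7 4-methoxybenzylmagnesium chloride
Product: 8 (1S)-2-(4-methoxyphenyl)-1-[(1R)-2,6,6-trimethylcyclohex-2-en-1-yl]ethan-1-ol
Conditions: CeCl3, THF, −78 °C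
Reagents that add atoms: none
Why: Organocerium 1,2-addition (enolisation suppressed) under Felkin–Anh control with the quaternary C4 anti to the nucleophile, which should set C6 as (S); the minor epimer is removed by chromatography.

Step 6
Reactants: 8 homoallylic alcohol
Product: 9 (1S)-2-(4-methoxyphenyl)-1-[(1R,2S,6S)-1,3,3-trimethyl-7-oxabicyclo[4.1.0]heptan-2-yl]ethan-1-ol (epoxide cis to the carbinol side chain)
Conditions: VO(acac)2 (5 mol%), t-BuOOH, toluene, 0 °C → rt
Reagents that add atoms: tert-butyl hydroperoxide, CC(C)(C)OO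
Why: Hydroxyl-directed epoxidation of a homoallylic alcohol, in which the vanadium alkoxide delivers oxygen to the face of C1=C10 that carries the side chain.

Step 7
Reactants: 9 cis-epoxy alcohol
Product: 10 (1S,5R,6S,10R)-12-methoxypodocarpa-8,11,13-triene-1,6-diol (1-OH and 6-OH cis to C20; H-5 trans to C20)
Conditions: BF3·OEt2, CH2Cl2, −78 → −40 °C
Reagents that add atoms: none
Why: Friedel–Crafts epoxide–arene cyclisation: ionisation at tertiary C10 and attack of the anisole ring (both carbons ortho to the CH2 are equivalent) on the face opposite the C1–O–BF3 group through a chair-like ring B should give the trans A/B fusion with C20 cis to 1-OH, the C1–O bond staying intact.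

Step 8
Reactants: 10 tricyclic diol
Product: 11 (1S,5R,6S,10R)-6-hydroxy-12-methoxypodocarpa-8,11,13-trien-1-yl acetate
Conditions: Ac2O, pyridine, DMAP (cat.), CH2Cl2, 0 °C
Reagents that add atoms: acetic anhydride, CC(=O)OC(C)=O
Why: Sterically differentiated acylation: the equatorial 1-OH should be acetylated while the axial 6-OH, flanked by two syn-axial methyls (C20 and one C4 methyl), should stay free.

Step 9
Reactants: 12 2,2-dimethyl-1,3-dioxolan-4-one
Product: 14 2,2-dimethyl-1,3-dioxol-4-yl diphenyl phosphate, via potassium enolate 13 (not isolated)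
Conditions: KN(SiMe3)2, THF, −78 °C; (PhO)2P(O)Cl, HMPA
Reagents that add atoms: diphenyl phosphorochloridate, O=P(Cl)(Oc1ccccc1)Oc1ccccc1
Why: O-Phosphorylation of a lactone enolate, the standard entry to ketene acetal phosphates.

Step 10
Reactants: 14 ketene acetal phosphate; 15 (trimethylsilyl)methylmagnesium chloride
Product: 16 2,2-dimethyl-4-[(trimethylsilyl)methyl]-1,3-dioxole
Conditions: Ni(acac)2 (5 mol%), THF, 0 °C → rt
Reagents that add atoms: none
Why: Kumada-type cross-coupling of an enol phosphate with Me3SiCH2MgCl, which should give the allylsilane with the enediol ether ring intact.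

Step 11
Reactants: 11 arene acetate; 16 silylmethyl dioxole
Product: 17 meta photocycloadduct (new bonds C11–C15 / C13–C16 / C12–C14; 15,16-O-isopropylidene exo; 16-CH2SiMe3 endo; two-carbon bridge anti to C20; 12-OMe on the cyclopropane)
Conditions: hν (254 nm, low-pressure Hg lamp, quartz), 16 (8 equiv), cyclohexane, 15 °C, degassed
Reagents that add atoms: none
Why: Arene–alkene meta photocycloaddition: the singlet-excited anisole ring C forms an exciplex with the dioxole C=C, which bonds to C11 and C13, the two carbons flanking the methoxy-bearing C12 (the usual 2,6-mode of alkoxyarenes), and the resulting C12 / C14–C8–C9 biradical collapses to the C12–C14 cyclopropane. The closest known reaction type is the intermolecular meta photocycloaddition of anisoles to 1,3-dioxoles and other enol ethers. Ring D (C11–C15–C16–C13–C12) closes as a formal (3+2) cycloaddition across the meta carbons C11/C13, and the temporary three-membered ring closes by radical recombination at the unsubstituted allyl terminus C14 rather than at C9, which is shielded by the quaternary C10. C11 and C13 should be set by approach of the alkene to the arene face anti to the axial C20 methyl, C15 and C16 by the exo orientation of the dioxole ring (ketal carbon turned away from the π face), and C12 and C14 follow from the ring geometry. The step needs orientational selectivity (silylmethyl-bearing carbon to C13, CH to C11), which should come from the endo CH2SiMe3 group avoiding the peri region of ring A (C1–H, C10) next to C11; meta over ortho addition is expected for the donor–donor pair anisole / enol ether.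

Step 12
Reactants: 17 meta photocycloadduct
Product: 19 (1S,5R,6S,10R)-6,15-dihydroxy-12-oxo tetracyclic 8,16-diene 1-acetate (target isomer bearing C12=O and exo 15-OH), via keto acetonide 18 (not isolated)
Conditions: TsOH·H2O (0.3 equiv), THF/H2O 5:1, rt
Reagents that add atoms: water, O
Why: Acid opens the donor-substituted cyclopropane by protonation at C14 (oxocarbenium at C12, hydrolysed to the bridge ketone, leaving C8=C9 and C14H2), and the β-silyl ketal then undergoes Peterson-type elimination across C16–C17 with loss of acetone, which should give the exocyclic methylene and the free 15-OH without breaking the C15–O bond.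

Step 13
Reactants: 19 keto allylic alcohol
Product: 21 12,15-diol (12-OH and 15-OH both syn to each other; 12S), via diethylboron chelate 20 (not isolated)
Conditions: Et2BOMe, THF/MeOH 4:1, −78 °C; NaBH4; then AcOH, MeOH azeotrope
Reagents that add atoms: none
Why: Narasaka–Prasad syn-selective reduction: the diethylboron chelate between the exo 15-oxygen and the C12 carbonyl covers the C15–C16 side, so external hydride should add to C12 from the open face over C8=C9/C14 and place 12-OH syn to the two-carbon bridge.

Step 14
Reactants: 21 12,15-diol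
Product: 22 target CNP0149338.1
Conditions: MnO2 (excess), CH2Cl2, rt
Reagents that add atoms: none
Why: Chemoselective MnO2 oxidation of the allylic 15-OH to the α-methylene ketone, under which the saturated 6- and 12-hydroxyls should not be oxidised.

**Compound list**

1 | 2,4,4-trimethylcyclohex-2-en-1-one | CC1=CC(C)(C)CCC1=O | starting material
2 | (S)-2,4,4-trimethylcyclohex-2-en-1-ol | CC1=CC(C)(C)CC[C@@H]1O | intermediate
3 | tributyl({[(1S)-2,4,4-trimethylcyclohex-2-en-1-yl]oxy}methyl)stannane | CC1=CC(C)(C)CC[C@@H]1OC[Sn](CCCC)(CCCC)CCCC | intermediate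
4 | {[(1S)-2,4,4-trimethylcyclohex-2-en-1-yl]oxy}methyllithium (not isolated) | CC1=CC(C)(C)CC[C@@H]1OC[Li] | intermediate
5 | [(1R)-2,6,6-trimethylcyclohex-2-en-1-yl]methanol | OC[C@H]1C(C)=CCCC1(C)C | intermediate
6 | (1R)-2,6,6-trimethylcyclohex-2-ene-1-carbaldehyde | O=C[C@H]1C(C)=CCCC1(C)C | intermediate
7 | 4-methoxybenzylmagnesium chloride | COc1ccc(C[Mg]Cl)cc1 | starting material
8 | (1S)-2-(4-methoxyphenyl)-1-[(1R)-2,6,6-trimethylcyclohex-2-en-1-yl]ethan-1-ol | COc1ccc(C[C@H](O)[C@@H]2C(C)(C)CCC=C2C)cc1 | intermediate
9 | (1S)-2-(4-methoxyphenyl)-1-[(1R,2S,6S)-1,3,3-trimethyl-7-oxabicyclo[4.1.0]heptan-2-yl]ethan-1-ol | COc1ccc(C[C@H](O)[C@@H]2C(C)(C)CC[C@@H]3O[C@]23C)cc1 | intermediate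
10 | (1S,5R,6S,10R)-12-methoxypodocarpa-8,11,13-triene-1,6-diol | COc1ccc2C[C@H](O)[C@@H]3C(C)(C)CC[C@H](O)[C@@]3(C)c2c1 | intermediate
11 | (1S,5R,6S,10R)-6-hydroxy-12-methoxypodocarpa-8,11,13-trien-1-yl acetate | COc1ccc2C[C@H](O)[C@@H]3C(C)(C)CC[C@H](OC(C)=O)[C@@]3(C)c2c1 | intermediate
12 | 2,2-dimethyl-1,3-dioxolan-4-one | CC1(C)OCC(=O)O1 | starting material
13 | potassium 2,2-dimethyl-1,3-dioxol-4-olate (not isolated) | CC1(C)OC=C([O-])O1.[K+] | intermediate
14 | 2,2-dimethyl-1,3-dioxol-4-yl diphenyl phosphate | CC1(C)OC=C(OP(=O)(Oc2ccccc2)Oc2ccccc2)O1 | intermediate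
15 | (trimethylsilyl)methylmagnesium chloride | C[Si](C)(C)C[Mg]Cl | starting material
16 | 2,2-dimethyl-4-[(trimethylsilyl)methyl]-1,3-dioxole | CC1(C)OC=C(C[Si](C)(C)C)O1 | intermediate
17 | meta photocycloadduct of 11 and 16 (C11–C15, C13–C16 and C12–C14 bonds; exo acetonide; endo CH2SiMe3 on C16) | CC(=O)O[C@H]1CCC(C)(C)[C@H]2[C@@H](O)CC3=C([C@]12C)[C@H]4[C@@H]5OC(C)(C)O[C@]5(C[Si](C)(C)C)[C@H]6[C@@H]3[C@@]46OC | intermediate
18 | 12-oxo-15,16-O-isopropylidene-16-(trimethylsilylmethyl) bicyclo[3.2.1]octenone stage (not isolated) | CC(=O)O[C@H]1CCC(C)(C)[C@H]2[C@@H](O)CC3=C([C@]12C)[C@H]4[C@@H]5OC(C)(C)O[C@]5(C[Si](C)(C)C)[C@@H](C3)C4=O | intermediate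
19 | 12-oxo-15-hydroxy isomer of the target (15-OH exo, syn to C12) | CC(=O)O[C@H]1CCC(C)(C)[C@H]2[C@@H](O)CC3=C([C@]12C)[C@H]4[C@H](O)C(=C)[C@@H](C3)C4=O | intermediate
20 | 15-O-diethylboryl derivative of 19, chelated to the C12 carbonyl (not isolated) | CC(=O)O[C@H]1CCC(C)(C)[C@H]2[C@@H](O)CC3=C([C@]12C)[C@H]4[C@H](OB(CC)CC)C(=C)[C@@H](C3)C4=O | intermediate
21 | 15-dihydro target (12S,15S syn-diol) | CC(=O)O[C@H]1CCC(C)(C)[C@H]2[C@@H](O)CC3=C([C@]12C)[C@H]4[C@H](O)C(=C)[C@@H](C3)[C@@H]4O | intermediate
22 | CNP0149338.1, (1S,5R,6S,10R,11R,12S,13R) | C=C1C(=O)[C@@H]2C3=C(C[C@H]1[C@@H]2O)C[C@H](O)[C@@H]1C(C)(C)CC[C@H](OC(C)=O)[C@@]31C | target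

**Step count and risks**

Total step count: 14. Longest linear sequence: 12 (steps 1–8 and 11–14); steps 9–10 are the dioxole branch.

Steps most likely to fail:

1. Step 11. The excited-state pairing may divert to ortho (2+2) addition or electron-transfer pathways with the electron-rich silyl dioxole, or the alkene may add with poor orientational or facial selectivity. Fallback, setting out from diol 10 and re-entering at 19:
   - Birch reduction (Li, NH3, t-BuOH, THF, −78 °C) should give the dihydroanisole F1.
   - Oxalic acid in aqueous MeOH should hydrolyse it to the β,γ-unsaturated ketone F2, with the olefin held at C8=C9.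
   - The lithium dienolate (LiN(i-Pr)2, 3.3 equiv, THF, −78 °C, the two hydroxyls riding as alkoxides) is alkylated at C11 with 2,3-dibromopropene anti to C20 to give the bromoallyl ketone F3.
   - Intramolecular ketone α-alkenylation (Pd(PPh3)4, KOt-Bu, THF, 60 °C, through a C-bound palladium enolate at C13) should close C13–C16 to the bicyclic ketone diol F4.
   - Selective acetylation of the equatorial 1-OH gives the acetate F5.
   - Allylic oxidation with SeO2/t-BuOOH at C15, the only non-bridgehead allylic position of the exocyclic olefin, returns to 19.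

2. Step 7. The tertiary C10 cation may undergo 1,2-hydride shift (epoxide-to-ketone rearrangement) or elimination faster than it is captured by the weakly activated arene position. Fallback, setting out from 9 and re-entering at 10: homolytic epoxide opening with Cp2TiCl (trivalent titanium, from Cp2TiCl2, Mn dust, 2,4,6-collidine hydrochloride, THF) should give the tertiary C10 radical with the titanium alkoxide on C1. Radical addition to the arene and rearomatisation (radical arylation of an epoxide) avoids the cation altogether; no new isolated compound is involved.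

3. Step 13. Incomplete chelation, internal hydride delivery from the 15-oxygen, or attack from the C15–C16 side may erode facial selectivity at C12. Fallback, setting out from 17 and re-entering at 21:
   - PPTS in wet acetone should stop the acid cascade at the keto acetonide 18, which is isolated here.
   - NaBH4 (MeOH, 0 °C) then reduces C12 under steric control of the intact exo acetonide, which blocks the C15–C16 face, to give the 12-alcohol F6.
   - TsOH·H2O in THF/H2O finally triggers the Peterson-type elimination and deketalisation to 21.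

Further compounds
F1 | step 11 | (1S,5R,6S,10R)-12-methoxypodocarpa-8,12-diene-1,6-diol | COC1=CCC2=C(C1)[C@]3(C)[C@@H](O)CCC(C)(C)[C@H]3[C@@H](O)C2
F2 | step 11 | (1S,5R,6S,10R)-1,6-dihydroxypodocarp-8-en-12-one | O=C1CCC2=C(C1)[C@]3(C)[C@@H](O)CCC(C)(C)[C@H]3[C@@H](O)C2
F3 | step 11 | 11-(2-bromoprop-2-en-1-yl) derivative of F2 (side chain anti to C20) | O=C1CCC2=C([C@H]1CC(Br)=C)[C@]3(C)[C@@H](O)CCC(C)(C)[C@H]3[C@@H](O)C2
F4 | step 11 | 15-deoxy-1-O-deacetyl analogue of 19 (C12 ketone, C15H2, C16=CH2) | O[C@H]1CCC(C)(C)[C@H]2[C@@H](O)CC3=C([C@]12C)[C@H]4CC(=C)[C@@H](C3)C4=O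
F5 | step 11 | 1-acetate of F4 | CC(=O)O[C@H]1CCC(C)(C)[C@H]2[C@@H](O)CC3=C([C@]12C)[C@H]4CC(=C)[C@@H](C3)C4=O
F0 | step 7 | none | none
F6 | step 13 | 12-alcohol of 18 (12-OH syn to the acetonide-bearing bridge) | CC(=O)O[C@H]1CCC(C)(C)[C@H]2[C@@H](O)CC3=C([C@]12C)[C@H]4[C@@H]5OC(C)(C)O[C@]5(C[Si](C)(C)C)[C@@H](C3)[C@@H]4O
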